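I decided to drop the clock and divide the rate at which target appears by the rate at which reagent is lost, so that time falls out and two amounts remain: the reagent charged and the substrate that can be used up while the solution keeps its dissolved share.

common to all: solid substrate 0.10 M; free catalyst 0.24 mM
- north-east: reagent 0.035 M; run made earlier
- north-west: reagent 0.053 M; run made earlier
- flask: reagent 0.0700 M; time 8.0 min

| run | time / min | target / % | starting material / % |
|---|---|---|---|
| north-east | 0.833 | 18.2 | 12.8 |
| north-east | 1.33 | 24.7 | 13.2 |
| north-east | 2.50 | 32.4 | 14.3 |
| north-east | 5.00 | 34.0 | 13.6 |
| north-east | 10.0 | 34.5 | 14.4 |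
| north-west | 0.833 | 19.7 | 12.8 |
| north-west | 2.50 | 42.7 | 14.6 |
| north-west | 4.00 | 50.0 | 13.4 |
| north-west | 6.00 | 51.1 | 13.8 |
| north-west | 10.0 | 53.4 | 12.7 |

(readings scatter by 0.5 percentage points)

- given per volume of solution although it is solid: solid substrate
- at the start none of the solid substrate is in solution
- starting material is what solid substrate becomes in solution
- starting material means what is dissolved; the solid is not counted in it

1. the target standing at 8.0 min, as a percentage of the solid substrate charged
2. concentration of starting material in solution at 8.0 min, in percent of saturation

At their last readings the north-east run held 0.986 and the north-west run 1.01 of target per reagent charged, so I took the ratio as one to one. Starting material read between 12.7% and 14.6% throughout both runs, and the last readings average 13.6%, a share I called s. With c_B the reagent charged and c_S the solid substrate charged, I reckoned: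

ρ = c_B / [c_S (1 − s)] = 0.810

I called ρ the reagent share, reagent set against the substrate not held dissolved. In this flask it stood below one, so I expected reagent to give out first, at a ceiling c_B/c_S of 70.0%, with 16.4% still solid and the solution holding its level. The north-west run had reached 94.3% of its ceiling at 4.00 min, so I placed this flask just under its ceiling at 8.0 min.

The forecast, reckoned separately from mine, gave 68.5% and 99.5%, on the ground that "Target plateaus match the reagent charged".

The flask gave 68.4% and 99.9%.

    catalyst intermediate B ⇌ free catalyst + target (K = 0.0400 M, k = 380 s⁻¹)
    reagent + free catalyst → catalyst intermediate A (k = 500 L mol⁻¹ s⁻¹)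
    solid substrate ⇌ starting material, rate k3*(cs3 - [starting material]) while solid is left; crystals form when [starting material] > cs3 (solubility = 14.0 mM, k = 0.450 s⁻¹)
    starting material + catalyst intermediate A ⇌ catalyst intermediate B (K = 25.0 L mol⁻¹, k = 180 L mol⁻¹ s⁻¹)
    free catalyst → spent catalyst (k = 0.0200 s⁻¹)

The neighbouring flask, charged with 0.028 M of reagent and otherwise like this one, has a reagent share of 0.324, lower than this flask's, and a ceiling of 28.0%. It gave 27.9% of target at 8.00 min. Reagent was its limiting reagent, with 0.43% of its charge left, while solid substrate still stood at 58.1%.

The earlier runs and the new flask are simulated from invented constants; noise was put on by code.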